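The 2-pyranone ring is traced back to a furan. Its carbons C2, C3(OMe), C4(OMe) and C5 are the four ring carbons of 3,4-dimethoxyfuran, and C6–O1 is the C–O bond of a secondary 2-furylcarbinol. A singlet-oxygen Achmatowicz ring expansion turns this racemic carbinol, which already carries the complete E-configured side chain, in one operation into a 6-hydroxy-2H-pyran-3(6H)-one. It forms the O1–C2 bond and the six-membered ring, keeps both methoxy groups in place and leaves a ketone at C5 (target numbering) as the handle for the last methyl group. The carbinol comes from 2-lithio-3,4-dimethoxyfuran and a β,γ-unsaturated aldehyde; lactol oxidation, enol triflation and Stille methylation complete lehualide E.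

Key step: step 5

Remark: counted from the target, the side chain is 3-methyl-9-phenylnon-2-enyl (six CH2 groups between the alkene and the phenyl ring). The furylcarbinol is therefore a 4-methyl-10-phenyldec-3-en-1-ol and the ring-expanded lactol carries a 3-methyl-9-phenylnon-2-enyl group; names with one more chain carbon would not fit the target, and the corrected names are used below. The target has no stereocentre, only the E alkene. The furylcarbinol, the lactol and the dione are racemic, and their centres become sp2 carbons later. 3,4-Dimethoxyfuran is assumed to be purchasable.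

Step 1
Reactants: 1 (6-bromohexyl)benzene
Product: 2 8-phenyloct-1-yne
Conditions: LiC≡CH·H2NCH2CH2NH2, DMSO, 10 °C → rt
Reagents that add atoms: lithium acetylide–ethylenediamine complex, [Li]C#C.NCCN
Why: SN2 alkylation of lithium acetylide by an unhindered primary bromide in DMSO is a standard terminal-alkyne synthesis, and the ethylenediamine complex keeps the acetylide monomeric and suppresses dialkylation.

Step 2
Reactants: 2 8-phenyloct-1-yne; 3 ethylene oxide
Product: 6 (E)-4-methyl-10-phenyldec-3-en-1-ol, via alkenylalane 4 (not isolated), via lithium alkenylalanate 5 (not isolated)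
Conditions: AlMe3, Cp2ZrCl2 (cat.), CH2Cl2, 0 °C → rt; evaporate excess AlMe3, hexane; n-BuLi, 0 °C; ethylene oxide (THF solution), 0 °C → rt; H2O
Reagents that add atoms: trimethylaluminium, C[Al](C)C
Why: The zirconium-catalysed Negishi carboalumination adds methyl and aluminium syn across the terminal alkyne with aluminium at the terminus, which fixes the E trisubstituted alkene, and the derived butyl alanate transfers its alkenyl group to ethylene oxide with retention of geometry (epoxide opening by an alkenylalanate).

Step 3
Reactants: 6 (E)-4-methyl-10-phenyldec-3-en-1-ol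
Product: 7 (E)-4-methyl-10-phenyldec-3-enal
Conditions: Dess–Martin periodinane, pyridine, CH2Cl2, 0 °C → rt; used at once
Reagents that add atoms: none
Why: Dess–Martin oxidation stops cleanly at the aldehyde under buffered, non-aqueous conditions, so the β,γ double bond should neither migrate into conjugation nor lose its E geometry.

Step 4
Reactants: 8 3,4-dimethoxyfuran; 7 (E)-4-methyl-10-phenyldec-3-enal
Product: 10 (±)-(E)-1-(3,4-dimethoxyfuran-2-yl)-4-methyl-10-phenyldec-3-en-1-ol, via 2-lithio-3,4-dimethoxyfuran 9 (not isolated)
Conditions: n-BuLi, THF, −78 → 0 °C; then 7, −78 °C; H2O; chromatography on Et3N-deactivated silica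
Reagents that add atoms: none
Why: n-BuLi deprotonates the furan at C2 (α to the ring oxygen and ortho to a methoxy group; C2 and C5 are equivalent by symmetry), and 1,2-addition of the furyllithium to the aldehyde at −78 °C should give the secondary carbinol, whose new stereocentre forms racemic and needs no control because it becomes sp2 in the target.

Step 5
Reactants: 10 (±)-(E)-1-(3,4-dimethoxyfuran-2-yl)-4-methyl-10-phenyldec-3-en-1-ol
Product: 13 6-hydroxy-4,5-dimethoxy-2-[(E)-3-methyl-9-phenylnon-2-enyl]-2H-pyran-3(6H)-one (racemic mixture of lactol epimers), via furan endoperoxide 11 (not isolated), via open-chain Z-ene-dione 12 (not isolated)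
Conditions: O2, visible light, tetraphenylporphyrin (cat.), CH2Cl2, −78 °C, stopped when 10 is consumed; then Me2S, −78 °C → rt
Reagents that add atoms: dioxygen (as singlet oxygen), O=O
Why: Singlet oxygen adds across furan C2 and C5 of 10 in a [4+2] cycloaddition to give endoperoxide 11, whose O–O bond is cleaved reductively by Me2S so that the bicycle collapses to the Z-configured 2-ene-1,4-dicarbonyl compound 12, with a ketone at the former furan C2 and an aldehyde at the former C5. The secondary hydroxyl next to the ketone then adds to the aldehyde carbon in a 6-exo-trig hemiacetalisation that closes the dihydropyranone ring of 13, the Z geometry inherited from the furan holding the two ends within reach. This is the photooxygenation variant of the Achmatowicz rearrangement of 2-furylcarbinols, and the two methoxy groups ride through as spectators that make the diene more electron-rich. The lactol carbon and the retained carbinol carbon form without control as a racemic mixture of diastereomers, which is harmless because both become sp2 carbons in later steps. The step needs chemoselectivity for the furan over the trisubstituted side-chain alkene (Schenck ene reaction) and over the tetrasubstituted dimethoxy alkene of the product; the much faster cycloaddition to an electron-rich furan, the low temperature, the aprotic medium and ending the irradiation at full conversion of 10 should secure it, helped by the deactivating keto group on the product alkene.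

Step 6
Reactants: 13 6-hydroxy-4,5-dimethoxy-2-[(E)-3-methyl-9-phenylnon-2-enyl]-2H-pyran-3(6H)-one
Product: 14 (±)-3,4-dimethoxy-6-[(E)-3-methyl-9-phenylnon-2-enyl]-2H-pyran-2,5(6H)-dione
Conditions: Ag2CO3 on Celite, toluene, 80 °C
Reagents that add atoms: none
Why: Fétizon oxidation converts lactols into lactones under neutral heterogeneous conditions that should leave the trisubstituted alkene and the enol ethers untouched.

Step 7
Reactants: 14 (±)-3,4-dimethoxy-6-[(E)-3-methyl-9-phenylnon-2-enyl]-2H-pyran-2,5(6H)-dione
Product: 16 3,4-dimethoxy-6-[(E)-3-methyl-9-phenylnon-2-enyl]-2-oxo-2H-pyran-5-yl trifluoromethanesulfonate, via 5-hydroxy-2-pyranone tautomer 15 (not isolated)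
Conditions: PhNTf2, Et3N, CH2Cl2, 0 °C → rt
Reagents that add atoms: N-phenylbis(trifluoromethanesulfonimide), O=S(=O)(N(c1ccccc1)S(=O)(=O)C(F)(F)F)C(F)(F)F
Why: Enol triflate formation is regiospecific here because the only α-hydrogen of the C5 ketone is H6, whose removal by the amine gives the aromatic 2-pyranon-5-olate (the anion of tautomer 15) that is O-sulfonylated by PhNTf2; any 15 already present in crude 14 converges on the same product.

Step 8
Reactants: 16 3,4-dimethoxy-6-[(E)-3-methyl-9-phenylnon-2-enyl]-2-oxo-2H-pyran-5-yl trifluoromethanesulfonate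
Product: 17 lehualide E, 3,4-dimethoxy-5-methyl-6-[(E)-3-methyl-9-phenylnon-2-enyl]-2H-pyran-2-one
Conditions: Me4Sn, Pd(PPh3)4 (cat.), LiCl, DMF, 80 °C
Reagents that add atoms: tetramethylstannane, C[Sn](C)(C)C
Why: Stille coupling, in which oxidative addition of the zerovalent palladium complex into the enol triflate C–O bond, chloride-assisted transfer of a methyl group from tin and reductive elimination install the C5 methyl under neutral conditions that should spare the lactone and the skipped diene.

Compound list
1 | (6-bromohexyl)benzene | BrCCCCCCc1ccccc1 | starting material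
2 | 8-phenyloct-1-yne | C#CCCCCCCc1ccccc1 | intermediate
3 | ethylene oxide (oxirane) | C1CO1 | starting material
4 | (E)-dimethyl(2-methyl-8-phenyloct-1-enyl)alane | C[Al](C)/C=C(\C)CCCCCCc1ccccc1 | intermediate
5 | lithium (E)-butyldimethyl(2-methyl-8-phenyloct-1-enyl)alanate | [Li+].CCCC[Al-](C)(C)/C=C(\C)CCCCCCc1ccccc1 | intermediate
6 | (E)-4-methyl-10-phenyldec-3-en-1-ol | OCC/C=C(\C)CCCCCCc1ccccc1 | intermediate
7 | (E)-4-methyl-10-phenyldec-3-enal | O=CC/C=C(\C)CCCCCCc1ccccc1 | intermediate
8 | 3,4-dimethoxyfuran | COc1cocc1OC | starting material
9 | (3,4-dimethoxyfuran-2-yl)lithium | [Li]c1occ(OC)c1OC | intermediate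
10 | (E)-1-(3,4-dimethoxyfuran-2-yl)-4-methyl-10-phenyldec-3-en-1-ol (racemic) | COc1coc(C(O)C/C=C(\C)CCCCCCc2ccccc2)c1OC | intermediate
11 | 1-[(E)-1-hydroxy-4-methyl-10-phenyldec-3-enyl]-5,6-dimethoxy-2,3,7-trioxabicyclo[2.2.1]hept-5-ene | COC1=C(OC)C2(C(O)C/C=C(\C)CCCCCCc3ccccc3)OC1OO2 | intermediate
12 | (2Z,7E)-5-hydroxy-2,3-dimethoxy-8-methyl-4-oxo-14-phenyltetradeca-2,7-dienal (racemic) | O=C/C(OC)=C(OC)\C(=O)C(O)C/C=C(\C)CCCCCCc1ccccc1 | intermediate
13 | 6-hydroxy-4,5-dimethoxy-2-[(E)-3-methyl-9-phenylnon-2-enyl]-2H-pyran-3(6H)-one (racemic, both lactol epimers) | COC1=C(OC)C(=O)C(C/C=C(\C)CCCCCCc2ccccc2)OC1O | intermediate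
14 | 3,4-dimethoxy-6-[(E)-3-methyl-9-phenylnon-2-enyl]-2H-pyran-2,5(6H)-dione (racemic) | COC1=C(OC)C(=O)C(C/C=C(\C)CCCCCCc2ccccc2)OC1=O | intermediate
15 | 5-hydroxy-3,4-dimethoxy-6-[(E)-3-methyl-9-phenylnon-2-enyl]-2H-pyran-2-one | COc1c(O)c(C/C=C(\C)CCCCCCc2ccccc2)oc(=O)c1OC | intermediate
16 | 3,4-dimethoxy-6-[(E)-3-methyl-9-phenylnon-2-enyl]-2-oxo-2H-pyran-5-yl trifluoromethanesulfonate | COc1c(OS(=O)(=O)C(F)(F)F)c(C/C=C(\C)CCCCCCc2ccccc2)oc(=O)c1OC | intermediate
17 | lehualide E, 3,4-dimethoxy-5-methyl-6-[(E)-3-methyl-9-phenylnon-2-enyl]-2H-pyran-2-one | COc1c(C)c(C/C=C(\C)CCCCCCc2ccccc2)oc(=O)c1OC | target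

Total step count: 8. Longest linear sequence: 8 steps, from (6-bromohexyl)benzene 1 to lehualide E 17; ethylene oxide 3 and 3,4-dimethoxyfuran 8 enter as bought.

Steps most likely to fail

Step 5. The dimethoxy-substituted double bond that remains after the first cycloaddition, in 11 and in 13, is electron-rich and may take up a second molecule of singlet oxygen, which would cleave it by way of a dioxetane. The side-chain alkene may also undergo an ene reaction if irradiation runs on, and the endoperoxide may fragment before it is reduced. The fallback sets out from 10 and replaces the photooxygenation by the stepwise, ionic form of the ring expansion. Anodic 2,5-dimethoxylation (constant current, MeOH, Et4NOTs, carbon anode, −20 °C) selects the furan over the isolated alkene by its lower oxidation potential and should give (E)-1-(2,3,4,5-tetramethoxy-2,5-dihydrofuran-2-yl)-4-methyl-10-phenyldec-3-en-1-ol F1 as a diastereomer mixture. Brief hydrolysis with dilute aqueous acid (pyridinium p-toluenesulfonate, acetone/H2O, 0 °C) should unmask ene-dione 12, which closes to lactol 13, where the route is rejoined.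

Step 8. Transfer of a methyl group from tin to palladium is slow, and the triflate carbon is flanked by a methoxy group and the side chain. Sulfur–oxygen cleavage of the triflate back to the hydroxypyranone, or decay of the catalyst, may therefore overtake the coupling. The fallback sets out from 16 and inverts the polarity of the coupling. Miyaura borylation (bis(pinacolato)diboron, Pd(dppf)Cl2, KOAc, dioxane, 80 °C) should give 3,4-dimethoxy-6-[(E)-3-methyl-9-phenylnon-2-enyl]-5-(4,4,5,5-tetramethyl-1,3,2-dioxaborolan-2-yl)-2H-pyran-2-one F2. Suzuki–Miyaura methylation of F2 with MeI (Pd2(dba)3, P(o-tol)3, K2CO3, DMF/H2O, 60 °C) should then deliver 17 directly.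

Step 4. The α-methylene group of aldehyde 7 is activated by both the formyl group and the alkene, so the basic furyllithium may deprotonate it instead of adding. That would return aldehyde and let the double bond migrate into conjugation. The fallback sets out from alanate 5 (made as in step 2) and furyllithium 9 and reverses the polarity of the carbinol-forming bond, so that no enolisable aldehyde is involved. Alanate 5 and paraformaldehyde (THF, rt) should give (E)-3-methyl-9-phenylnon-2-en-1-ol F3. MsCl, 2,4,6-collidine and LiCl in DMF at 0 °C should convert it without allylic transposition into (E)-1-chloro-3-methyl-9-phenylnon-2-ene F4. Formylation of 9 with DMF (−78 °C → rt, then H2O) should give 3,4-dimethoxyfuran-2-carbaldehyde F5. Reactive barium, made from BaI2 and lithium biphenylide LiC12H10 in THF, should convert F4 at −78 °C into [(E)-3-methyl-9-phenylnon-2-enyl]barium chloride F6. Allylbarium reagents add to aldehydes at the unsubstituted α-carbon with retention of alkene geometry, so F6 and F5 at −78 °C should give carbinol 10, where the route is rejoined.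

Further compounds
F1 | step 5 | (E)-1-(2,3,4,5-tetramethoxy-2,5-dihydrofuran-2-yl)-4-methyl-10-phenyldec-3-en-1-ol (diastereomer mixture) | COC1=C(OC)C(OC)(C(O)C/C=C(\C)CCCCCCc2ccccc2)OC1OC
F2 | step 8 | 3,4-dimethoxy-6-[(E)-3-methyl-9-phenylnon-2-enyl]-5-(4,4,5,5-tetramethyl-1,3,2-dioxaborolan-2-yl)-2H-pyran-2-one | COc1c(B2OC(C)(C)C(C)(C)O2)c(C/C=C(\C)CCCCCCc3ccccc3)oc(=O)c1OC
F3 | step 4 | (E)-3-methyl-9-phenylnon-2-en-1-ol | OC/C=C(\C)CCCCCCc1ccccc1
F4 | step 4 | (E)-1-chloro-3-methyl-9-phenylnon-2-ene | ClC/C=C(\C)CCCCCCc1ccccc1
F5 | step 4 | 3,4-dimethoxyfuran-2-carbaldehyde | COc1coc(C=O)c1OC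
F6 | step 4 | [(E)-3-methyl-9-phenylnon-2-enyl]barium chloride | Cl[Ba]C/C=C(\C)CCCCCCc1ccccc1
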